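## Retrosynthetic overview

- The (E)-enol ester comes from O-acylation of a keto aldehyde. The keto aldehyde comes from ozonolysis of a cis-fused cyclohexene, built by Diels–Alder addition of a 2-thio diene to a tricyclic enone; this sets the two side-chain carbons cis.
- The tricyclic enone comes from a bicyclo[4.3.1]decane β-keto ester by hydroxymethylation and an acid cascade (decarboxylation, pyran closure, dehydration).
- The seven-membered ring is closed by a palladium-catalysed intramolecular allylic alkylation of a free tertiary allylic alcohol with the β-keto ester; this is the key C–C bond.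
- The cyclisation precursor comes from a vinylogous Mukaiyama aldol union of a cyclohexene carbaldehyde (catalytic asymmetric Diels–Alder, quaternary centre) with a bis-silyl dienolate of tert-butyl acetoacetate.
- Ring order: cyclohexene, then the seven-membered carbocycle, then the pyran; a temporary cyclohexene is then added and cleaved to give both side chains.

Assumption: the (S)-configured oxazaborolidinium catalyst of step 3 gives the (S)-aldehyde; if the observed sense is opposite, the (R)-catalyst is used.

Numbering used in names: tricyclic compounds are 6-oxatricyclo[6.3.2.0(4,13)]tridecanes. C1 is the methyl-bearing quaternary bridgehead, C2–C3 are CH2, C4 is the ring-fusion CH, C5 is CMe2, O6, C7 is OCH2, C8 is the CH next to the C9 ketone, C10 and C11 carry the side chains, C12 is the bridging CH2, C13 is the bridgehead CH.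

## Route

Step 1
Reactants: 1 2-methylbut-3-yn-2-ol
Product: 2 trimethyl[(2-methylbut-3-yn-2-yl)oxy]silane
Conditions: (Me3Si)2NH (0.6 equiv), Me3SiCl (2 mol%), neat, 60 °C
Reagents that add atoms: hexamethyldisilazane C[Si](C)(C)N[Si](C)(C)C
Why: O-silylation of the tertiary propargylic alcohol masks the hydroxyl for the Lewis-acid steps that follow; no stereocentre is formed.

Step 2
Reactants: 2 trimethyl[(2-methylbut-3-yn-2-yl)oxy]silane; 3 ethene
Product: 4 trimethyl[(2-methyl-3-methylidenepent-4-en-2-yl)oxy]silane
Conditions: ethene (1 atm), RuCl2(=CHPh)(PCy3)(H2IMes) (second-generation Grubbs catalyst, 3 mol%), CH2Cl2, 40 °C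
Reagents that add atoms: none
Why: Ruthenium-carbene ethene–alkyne cross-enyne metathesis converts the terminal alkyne into the 2-substituted buta-1,3-diene; no stereocentre is formed.

Step 3
Reactants: 4 trimethyl[(2-methyl-3-methylidenepent-4-en-2-yl)oxy]silane; 5 2-methylprop-2-enal
Product: 6 (1S)-1-methyl-4-[2-(trimethylsilyloxy)propan-2-yl]cyclohex-3-ene-1-carbaldehyde
Conditions: (S)-tetrahydro-1-(2-methylphenyl)-3,3-diphenyl-1H,3H-pyrrolo[1,2-c][1,3,2]oxazaborole (20 mol%), HN(SO2CF3)2 (16 mol%), CH2Cl2, −78 → −40 °C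
Reagents that add atoms: none
Why: Catalytic enantioselective Diels–Alder reaction in which the cationic oxazaborolidinium binds methacrolein and shields one face, the 2-substituted diene adds with "para" orientation, and the quaternary stereocentre (S) is set by the catalyst.

Step 4
Reactants: 7 4-methylideneoxetan-2-one (diketene); 8 2-methylpropan-2-ol
Product: 9 tert-butyl 3-oxobutanoate
Conditions: NaOAc (0.5 mol%), neat, 80–110 °C
Reagents that add atoms: none
Why: Acetoacetylation of the alcohol by acyl–oxygen ring opening of diketene; no stereocentre is formed.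

Step 5
Reactants: 9 tert-butyl 3-oxobutanoate
Product: 10 tert-butyl 3-(trimethylsilyloxy)but-2-enoate
Conditions: Me3SiCl, Et3N, hexane, rt
Reagents that add atoms: chlorotrimethylsilane C[Si](C)(C)Cl
Why: O-silylation of the β-keto ester gives the silyl enol ether, the first half of a Chan-type diene synthesis; no stereocentre is formed.

Step 6
Reactants: 10 tert-butyl 3-(trimethylsilyloxy)but-2-enoate
Product: 11 1-tert-butoxy-1,3-bis(trimethylsilyloxy)buta-1,3-diene
Conditions: LiN(iPr)2, THF, −78 °C; then Me3SiCl
Reagents that add atoms: chlorotrimethylsilane C[Si](C)(C)Cl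
Why: γ-Deprotonation and O-silylation of the ester dienolate give the bis-silyl dienol ether, a 1,3-bis-nucleophile whose γ-carbon reacts first; no stereocentre is formed.

Step 7
Reactants: 6 (1S)-1-methyl-4-[2-(trimethylsilyloxy)propan-2-yl]cyclohex-3-ene-1-carbaldehyde; 11 1-tert-butoxy-1,3-bis(trimethylsilyloxy)buta-1,3-diene
Product: 13 tert-butyl 5-hydroxy-5-[(1S)-4-(2-hydroxypropan-2-yl)-1-methylcyclohex-3-en-1-yl]-3-oxopentanoate (C5 epimers), via silylated aldol adduct 12 (not isolated)
Conditions: Ti(OiPr)4 (10 mol%), racemic 1,1'-bi-2-naphthol (10 mol%), THF, −78 °C → rt; then 1 M HCl, THF, 0 °C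
Reagents that add atoms: none
Why: Vinylogous Mukaiyama aldol addition of the dienolate γ-carbon to the non-enolisable aldehyde, followed by acidic desilylation; the new carbinol centre forms as an epimer mixture that is destroyed in step 10.

Step 8
Reactants: 13 tert-butyl 5-hydroxy-5-[(1S)-4-(2-hydroxypropan-2-yl)-1-methylcyclohex-3-en-1-yl]-3-oxopentanoate
Product: 14 tert-butyl (1R,6S)-5-hydroxy-6-methyl-3-oxo-9-(propan-2-ylidene)bicyclo[4.3.1]decane-2-carboxylate (C5 epimers)
Conditions: Pd(PPh3)4 (5 mol%), Et3B (30 mol%), THF (0.02 M), 50 °C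
Reagents that add atoms: none
Why: Proposed new method: a dehydrative intramolecular Tsuji–Trost closure of a bridged seven-membered ring from a free tertiary allylic alcohol, in which Et3B turns the hydroxyl into a borate leaving group, zerovalent palladium ionises it to the exocyclic 1,1-dimethyl π-allyl complex, η3–η1–η3 exchange through the CMe2 terminus lets palladium reach the face anti to the tether, and the enol of the β-keto ester attacks the less hindered ring terminus (seven- instead of nine-membered ring), so the 1,3-diaxial bridge fixes the new bridgehead C1 cis to the chain on C6; the closest known reaction type is the Et3B-promoted palladium-catalysed allylation of active methylene compounds with allylic alcohols (intermolecular) together with intramolecular Tsuji–Trost alkylations of allylic carbonates.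

Step 9
Reactants: 14 tert-butyl (1R,6S)-5-hydroxy-6-methyl-3-oxo-9-(propan-2-ylidene)bicyclo[4.3.1]decane-2-carboxylate; 15 formaldehyde
Product: 16 tert-butyl 5-hydroxy-2-(hydroxymethyl)-6-methyl-3-oxo-9-(propan-2-ylidene)bicyclo[4.3.1]decane-2-carboxylate (C2 and C5 epimers)
Conditions: 37% aq. HCHO (5 equiv), KHCO3 (20 mol%), THF, rt
Reagents that add atoms: none
Why: Crossed aldol hydroxymethylation at the only doubly activated carbon; either epimer of the new quaternary centre is acceptable because it is erased by decarboxylation in step 10.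

Step 10
Reactants: 16 tert-butyl 5-hydroxy-2-(hydroxymethyl)-6-methyl-3-oxo-9-(propan-2-ylidene)bicyclo[4.3.1]decane-2-carboxylate
Product: 19 (1S,4R,8S,13S)-1,5,5-trimethyl-6-oxatricyclo[6.3.2.0(4,13)]tridec-10-en-9-one, via diol ketone 17 (not isolated), via hydroxy tricycle 18 (not isolated)
Conditions: CF3CO2H/CH2Cl2 (1:4), 0 °C → rt; then TsOH·H2O (10 mol%), PhMe, 80 °C
Reagents that add atoms: none
Why: Acid cascade of tert-butyl ester acidolysis with decarboxylation, Markovnikov hydroalkoxylation of the isopropylidene group and acid-catalysed β-elimination of the carbinol; C8 equilibrates through the enol and C4 through reversible alkene protonation, and only the arrangement with H-4, H-8 and H-13 mutually cis can close the six-membered ether onto the axial C13–C8 bond.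

Step 11
Reactants: 20 3-methyl-2,5-dihydrothiophene 1,1-dioxide
Product: 21 trans-3-chloro-3-methyl-4-(phenylsulfanyl)thiolane 1,1-dioxide (racemic)
Conditions: PhSCl (1.05 equiv), CH2Cl2, 0 °C → rt
Reagents that add atoms: benzenesulfenyl chloride ClSc1ccccc1
Why: Electrophilic chlorosulfenylation through the episulfonium ion, opened by chloride at the tertiary carbon (anti addition); the racemic stereocentres are removed in step 12.

Step 12
Reactants: 21 trans-3-chloro-3-methyl-4-(phenylsulfanyl)thiolane 1,1-dioxide
Product: 22 3-methyl-4-(phenylsulfanyl)-2,5-dihydrothiophene 1,1-dioxide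
Conditions: 1,8-diazabicyclo[5.4.0]undec-7-ene (DBU, 1.2 equiv), CH2Cl2, 0 °C → rt
Reagents that add atoms: none
Why: Dehydrochlorination with base-mediated double-bond equilibration gives the vinyl sulfide 3-sulfolene, a bench-stable mask of the 2-thio diene; no stereocentre remains.

Step 13
Reactants: 19 (1S,4R,8S,13S)-1,5,5-trimethyl-6-oxatricyclo[6.3.2.0(4,13)]tridec-10-en-9-one; 22 3-methyl-4-(phenylsulfanyl)-2,5-dihydrothiophene 1,1-dioxide
Product: 24 cis-fused Diels–Alder adduct of 19 carrying the ring C10–CH2–C(CH3)=C(SPh)–CH2–C11, via thio diene 23 (not isolated)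
Conditions: 22 (4 equiv), 2,6-di-tert-butyl-4-methylphenol (5 mol%), PhMe, 135 °C, sealed tube
Reagents that add atoms: none
Why: Cheletropic loss of SO2 releases the 2-thio diene for a Diels–Alder reaction in which sulfur places its carbon "para" to the ketone-bearing C10, and suprafacial addition to the enone face anti to the C2–C4 bridge sets C10 and C11 with both new bonds cis on the convex face.

Step 14
Reactants: 24 cis-fused vinyl sulfide adduct
Product: 25 desulfurised adduct carrying the ring C10–CH2–C(CH3)=CH–CH2–C11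
Conditions: Raney Ni (W-2, acetone-deactivated), acetone/EtOH, rt
Reagents that add atoms: none
Why: Reductive desulfurisation (hydrogenolysis of the vinylic C–S bond) under ketone-sparing conditions leaves the trisubstituted alkene; the stereocentres are untouched.

Step 15
Reactants: 25 desulfurised adduct
Product: 26 2-[(1S,4R,8S,10R,11S,13S)-1,5,5-trimethyl-9-oxo-10-(2-oxopropyl)-6-oxatricyclo[6.3.2.0(4,13)]tridecan-11-yl]acetaldehyde
Conditions: O3, CH2Cl2/MeOH, −78 °C (Sudan red end point); then Me2S, −78 °C → rt
Reagents that add atoms: ozone [O-][O+]=O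
Why: Ozonolysis of the trisubstituted cyclohexene unveils the methyl ketone arm on C10 and the acetaldehyde arm on C11 with their cis relationship retained.

Step 16
Reactants: 27 3-methylbut-2-enoic acid
Product: 28 3-methylbut-2-enoic anhydride
Conditions: 27 (2 equiv in all), N,N'-dicyclohexylcarbodiimide (1 equiv, that is 0.5 equiv per acid), CH2Cl2, 0 °C → rt; the urea is filtered off
Reagents that add atoms: 3-methylbut-2-enoic acid (second molecule of 27) CC(C)=CC(=O)O
Why: Carbodiimide dehydration in which the O-acylisourea formed from one molecule of the acid is acylated by a second molecule of the acid to give the symmetrical anhydride and the urea; no stereocentre is formed.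

Step 17
Reactants: 26 2-[(1S,4R,8S,10R,11S,13S)-1,5,5-trimethyl-9-oxo-10-(2-oxopropyl)-6-oxatricyclo[6.3.2.0(4,13)]tridecan-11-yl]acetaldehyde; 28 3-methylbut-2-enoic anhydride
Product: 29 (E)-2-[(1S,4R,8S,10R,11S,13S)-1,5,5-trimethyl-9-oxo-10-(2-oxopropyl)-6-oxatricyclo[6.3.2.0(4,13)]tridecan-11-yl]ethenyl 3-methylbut-2-enoate
Conditions: 28 (3 equiv), Et3N (3 equiv), 4-(dimethylamino)pyridine (20 mol%), PhMe, 50 °C
Reagents that add atoms: none
Why: O-acylation of the aldehyde enolate (enol esterification), the aldehyde being the most readily enolised carbonyl; the bulky tertiary C11 substituent favours the E enol ester (minor Z isomer removed by chromatography) and the mild amine base leaves C10 unepimerised.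

## Compound list

1 | 2-methylbut-3-yn-2-ol | CC(C)(O)C#C | starting material
2 | trimethyl[(2-methylbut-3-yn-2-yl)oxy]silane | CC(C)(C#C)O[Si](C)(C)C | intermediate
3 | ethene | C=C | starting material
4 | trimethyl[(2-methyl-3-methylidenepent-4-en-2-yl)oxy]silane | C=CC(=C)C(C)(C)O[Si](C)(C)C | intermediate
5 | 2-methylprop-2-enal (methacrolein) | CC(=C)C=O | starting material
6 | (1S)-1-methyl-4-[2-(trimethylsilyloxy)propan-2-yl]cyclohex-3-ene-1-carbaldehyde | O=C[C@]1(C)CC=C(C(C)(C)O[Si](C)(C)C)CC1 | intermediate
7 | 4-methylideneoxetan-2-one (diketene) | C=C1CC(=O)O1 | starting material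
8 | 2-methylpropan-2-ol | CC(C)(C)O | starting material
9 | tert-butyl 3-oxobutanoate | CC(=O)CC(=O)OC(C)(C)C | intermediate
10 | tert-butyl 3-(trimethylsilyloxy)but-2-enoate (E/Z mixture) | CC(O[Si](C)(C)C)=CC(=O)OC(C)(C)C | intermediate
11 | 1-tert-butoxy-1,3-bis(trimethylsilyloxy)buta-1,3-diene | C=C(O[Si](C)(C)C)C=C(OC(C)(C)C)O[Si](C)(C)C | intermediate
12 | tert-butyl 3,5-bis(trimethylsilyloxy)-5-{(1S)-1-methyl-4-[2-(trimethylsilyloxy)propan-2-yl]cyclohex-3-en-1-yl}pent-2-enoate (C5 epimers; not isolated) | CC(C)(O[Si](C)(C)C)C1=CC[C@](C)(CC1)C(O[Si](C)(C)C)CC(O[Si](C)(C)C)=CC(=O)OC(C)(C)C | intermediate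
13 | tert-butyl 5-hydroxy-5-[(1S)-4-(2-hydroxypropan-2-yl)-1-methylcyclohex-3-en-1-yl]-3-oxopentanoate (C5 epimers) | CC(C)(O)C1=CC[C@](C)(CC1)C(O)CC(=O)CC(=O)OC(C)(C)C | intermediate
14 | tert-butyl (1R,6S)-5-hydroxy-6-methyl-3-oxo-9-(propan-2-ylidene)bicyclo[4.3.1]decane-2-carboxylate (C5 epimers; C2 epimers and enol) | O=C1C(C(=O)OC(C)(C)C)[C@@H]2C(=C(C)C)CC[C@@](C)(C2)C(O)C1 | intermediate
15 | formaldehyde | C=O | starting material
16 | tert-butyl 5-hydroxy-2-(hydroxymethyl)-6-methyl-3-oxo-9-(propan-2-ylidene)bicyclo[4.3.1]decane-2-carboxylate (bridgeheads as in 14; C2 and C5 epimers) | O=C1C(CO)(C(=O)OC(C)(C)C)[C@@H]2C(=C(C)C)CC[C@@](C)(C2)C(O)C1 | intermediate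
17 | 5-hydroxy-2-(hydroxymethyl)-6-methyl-9-(propan-2-ylidene)bicyclo[4.3.1]decan-3-one (bridgeheads as in 14; C2 and C5 epimers; not isolated) | O=C1C(CO)[C@@H]2C(=C(C)C)CC[C@@](C)(C2)C(O)C1 | intermediate
18 | (1S,4R,8S,13S)-11-hydroxy-1,5,5-trimethyl-6-oxatricyclo[6.3.2.0(4,13)]tridecan-9-one (C11 epimers; not isolated) | O=C1[C@@H]2COC(C)(C)[C@@H]3CC[C@@](C)(C[C@@H]32)C(O)C1 | intermediate
19 | (1S,4R,8S,13S)-1,5,5-trimethyl-6-oxatricyclo[6.3.2.0(4,13)]tridec-10-en-9-one | O=C1[C@@H]2COC(C)(C)[C@@H]3CC[C@@](C)(C[C@@H]32)C=C1 | intermediate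
20 | 3-methyl-2,5-dihydrothiophene 1,1-dioxide | CC1=CCS(=O)(=O)C1 | starting material
21 | trans-3-chloro-3-methyl-4-(phenylsulfanyl)thiolane 1,1-dioxide (racemic; one enantiomer drawn) | C[C@@]1(Cl)CS(=O)(=O)C[C@H]1Sc1ccccc1 | intermediate
22 | 3-methyl-4-(phenylsulfanyl)-2,5-dihydrothiophene 1,1-dioxide | CC1=C(Sc2ccccc2)CS(=O)(=O)C1 | intermediate
23 | [(3-methylbuta-1,3-dien-2-yl)sulfanyl]benzene (not isolated) | C=C(C)C(=C)Sc1ccccc1 | intermediate
24 | Diels–Alder adduct: 19 with a cis-fused cyclohexene on C10–C11 (C10–CH2–C(CH3)=C(SPh)–CH2–C11), both new bonds on the face anti to the C2–C4 bridge | O=C1[C@@H]2COC(C)(C)[C@@H]3CC[C@@](C)(C[C@@H]32)[C@H]4CC(Sc5ccccc5)=C(C)C[C@H]41 | intermediate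
25 | desulfurised adduct: as 24 with C10–CH2–C(CH3)=CH–CH2–C11 | O=C1[C@@H]2COC(C)(C)[C@@H]3CC[C@@](C)(C[C@@H]32)[C@H]4CC=C(C)C[C@H]41 | intermediate
26 | 2-[(1S,4R,8S,10R,11S,13S)-1,5,5-trimethyl-9-oxo-10-(2-oxopropyl)-6-oxatricyclo[6.3.2.0(4,13)]tridecan-11-yl]acetaldehyde | CC(=O)C[C@H]1C(=O)[C@@H]2COC(C)(C)[C@@H]3CC[C@@](C)(C[C@@H]32)[C@H]1CC=O | intermediate
27 | 3-methylbut-2-enoic acid | CC(C)=CC(=O)O | starting material
28 | 3-methylbut-2-enoic anhydride | CC(C)=CC(=O)OC(=O)C=C(C)C | intermediate
29 | (E)-2-[(1S,4R,8S,10R,11S,13S)-1,5,5-trimethyl-9-oxo-10-(2-oxopropyl)-6-oxatricyclo[6.3.2.0(4,13)]tridecan-11-yl]ethenyl 3-methylbut-2-enoate | CC(=O)C[C@H]1C(=O)[C@@H]2COC(C)(C)[C@@H]3CC[C@@](C)(C[C@@H]32)[C@H]1/C=C/OC(=O)C=C(C)C | target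

## Step count and fallbacks

Total step count: 17. Longest linear sequence: 11 steps (1–3, 7–10, 13–15, 17; the path through 4–6 is equally long).

**Step 8 (the proposed new cyclisation).** The hindered trisubstituted alkene may ionise slowly, and O-alkylation or elimination to a diene may compete. The fallback sets out from 13 and comes back at 14. It gives up the π-allylpalladium coupling and closes the ring as a carbocation (SN1') cycloalkylation: InCl3 (5 mol%) in toluene at 60–80 °C ionises the tertiary allylic alcohol, and the enol of the β-keto ester traps the allyl cation at its ring terminus. This is the known Lewis-acid-catalysed direct allylation of 1,3-dicarbonyl compounds with allylic alcohols. Ether formation by the secondary hydroxyl is reversible under these conditions, so the C-alkylated product accumulates. No new compound lies on this way (F0).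

**Step 10 (acid cascade).** Possible failures are closure of a five-membered ether through the ring cation, acid-promoted loss of formaldehyde, and dehydration to an α-methylene ketone before the ether closes. The fallback sets out from 14 (step 9 is left out) and comes back at 19. CF3CO2H, then TsOH·H2O in toluene at 80 °C, removes the ester by acidolysis and decarboxylation and dehydrates the carbinol to the bicyclic enone (1R,6S)-6-methyl-9-(propan-2-ylidene)bicyclo[4.3.1]dec-4-en-3-one F1. LiN(iPr)2 in THF at −78 °C forms the cross-conjugated enolate, which can only lie on C2 because C4 is vinylic, and monomeric formaldehyde gives the 2-(hydroxymethyl) enone F2. The epimerisable C2–H then lets catalytic camphorsulfonic acid in CH2Cl2 close the pyran to 19 as a separate, mild step.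

**Step 13 (Diels–Alder on the hindered enone).** The β-carbon sits next to the quaternary centre, and the thermal conditions cannot be accelerated by a Lewis acid while SO2 is being released. The fallback sets out from 19 and comes back at 26, using a more reactive oxygenated diene and cleavage at the acid oxidation level. 3-Methylbut-3-en-2-one, tert-butyldimethylsilyl triflate and Et3N give tert-butyl(dimethyl)[(3-methylbuta-1,3-dien-2-yl)oxy]silane F3. A Me2AlCl-promoted Diels–Alder reaction of this diene with 19 (CH2Cl2, −78 → −20 °C) gives the cis-fused silyl enol ether adduct F4, with the silyloxy carbon "para" to C10 and the same facial sense. Ozonolysis with Me2S work-up cleaves the silyl enol ether to the keto acid F5. EtSH, N,N'-dicyclohexylcarbodiimide and 4-(dimethylamino)pyridine then give the S-ethyl thioester F6, and Fukuyama reduction (Pd/C, Et3SiH, acetone) delivers keto aldehyde 26.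

## Further compounds

F0 | step 8 | none | none
F1 | step 10 | (1R,6S)-6-methyl-9-(propan-2-ylidene)bicyclo[4.3.1]dec-4-en-3-one | O=C1C[C@@H]2C(=C(C)C)CC[C@@](C)(C2)C=C1
F2 | step 10 | 2-(hydroxymethyl)-6-methyl-9-(propan-2-ylidene)bicyclo[4.3.1]dec-4-en-3-one (bridgeheads as in F1; C2 epimers) | O=C1C(CO)[C@@H]2C(=C(C)C)CC[C@@](C)(C2)C=C1
F3 | step 13 | tert-butyl(dimethyl)[(3-methylbuta-1,3-dien-2-yl)oxy]silane | C=C(C)C(=C)O[Si](C)(C)C(C)(C)C
F4 | step 13 | silyl enol ether adduct: 19 with a cis-fused cyclohexene on C10–C11 (C10–CH2–C(CH3)=C(OSiMe2tBu)–CH2–C11), new bonds anti to the C2–C4 bridge | O=C1[C@@H]2COC(C)(C)[C@@H]3CC[C@@](C)(C[C@@H]32)[C@H]4CC(O[Si](C)(C)C(C)(C)C)=C(C)C[C@H]41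
F5 | step 13 | 2-[(1S,4R,8S,10R,11S,13S)-1,5,5-trimethyl-9-oxo-10-(2-oxopropyl)-6-oxatricyclo[6.3.2.0(4,13)]tridecan-11-yl]acetic acid | CC(=O)C[C@H]1C(=O)[C@@H]2COC(C)(C)[C@@H]3CC[C@@](C)(C[C@@H]32)[C@H]1CC(=O)O
F6 | step 13 | S-ethyl 2-[(1S,4R,8S,10R,11S,13S)-1,5,5-trimethyl-9-oxo-10-(2-oxopropyl)-6-oxatricyclo[6.3.2.0(4,13)]tridecan-11-yl]ethanethioate | CC(=O)C[C@H]1C(=O)[C@@H]2COC(C)(C)[C@@H]3CC[C@@](C)(C[C@@H]32)[C@H]1CC(=O)SCC
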